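**Plan**

- Retrosynthesis: the coumarate C–O ester bond is cut first, then the ring bond O1–C2 of the 2,3,4,7-tetrahydrooxepine (O1, C2, C3, C4, C5=C6, C7). C2 carries O1, lies β to the aryl ketone through the CH2 group Ca and α to the carboxyl, so O1–C2 is the retron of a C7 alcohol adding to the Ca=C2 bond of a 2-alkyl-3-aroylacrylate.
- The open chain is then cut at Ca=C2 (Horner–Wadsworth–Emmons, arylglyoxal plus α-phosphono ester), at C5=C6 (Z-selective Wittig reaction of an α-alkoxy ketone with a carboxybutyl ylide) and at the bond between C6's side-chain CH2 and the ketone carbon (Grignard reagent plus Weinreb amide).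
- Forward: side-chain bromide → α-PMB-oxy ketone → Z-alkenoic acid → silylethyl ester → α-phosphono ester → aroylacrylate; PMB removal frees the C7 alcohol; the oxepine, the only ring formed, closes by oxa-Michael addition; then side-chain desilylation, coumaroylation and global fluoride deprotection.
- Stereochemistry: the single stereocentre (R)-C2 is set in the ring closure by a bifunctional cinchona amine–squaramide catalyst. The C5=C6 geometry comes from the α-alkoxy ketone Wittig reaction, the E side-chain alkene from SeO2 oxidation of the E-methyl group, and the E-acrylate from the olefination.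

Key step: step 12

Assumption: the sense of induction of the cinchona catalyst in this new ring closure cannot be derived from precedent; the squaramide is defined as the pseudo-enantiomer that delivers (R)-20.

**Route**

Step 1
Reactants: 1 5-bromo-2-methylpent-2-ene
Product: 2 (E)-5-bromo-2-methylpent-2-en-1-ol
Conditions: SeO2 (0.5 equiv), t-BuOOH (70% aq.), CH2Cl2, 0 °C → rt
Reagents that add atoms: selenium dioxide, O=[Se]=O; tert-butyl hydroperoxide, CC(C)(C)OO
Why: SeO2-catalysed allylic oxidation (ene reaction then [2,3]-sigmatropic shift) hydroxylates the methyl group trans to the chain of a gem-dimethyl trisubstituted alkene, which fixes the E side-chain geometry while the primary bromide stays inert.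

Step 2
Reactants: 2 (E)-5-bromo-2-methylpent-2-en-1-ol
Product: 3 [(E)-5-bromo-2-methylpent-2-enyloxy](tert-butyl)dimethylsilane
Conditions: TBSCl, imidazole, CH2Cl2, 0 °C → rt
Reagents that add atoms: tert-butyldimethylsilyl chloride, CC(C)(C)[Si](C)(C)Cl
Why: Imidazole-promoted silylation of a primary alcohol is routine and should leave the alkyl bromide untouched at this temperature.

Step 3
Reactants: 4 4-methoxybenzyl alcohol; 5 2-chloro-N-methoxy-N-methylacetamide
Product: 6 N-methoxy-2-[(4-methoxybenzyl)oxy]-N-methylacetamide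
Conditions: NaH, THF, 0 °C; then 5, Bu4NI (cat.), 0 °C → rt
Reagents that add atoms: none
Why: Williamson ether synthesis on an α-chloro amide, whose carbonyl-activated CH2Cl is a fast SN2 electrophile for the sodium alkoxide.

Step 4
Reactants: 3 [(E)-5-bromo-2-methylpent-2-enyloxy](tert-butyl)dimethylsilane; 6 N-methoxy-2-[(4-methoxybenzyl)oxy]-N-methylacetamide
Product: 8 (E)-7-(tert-butyldimethylsilyloxy)-1-[(4-methoxybenzyl)oxy]-6-methylhept-5-en-2-one, via alkylmagnesium bromide 7 (not isolated)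
Conditions: 3, Mg turnings (activated by 1,2-dibromoethane), THF, 40 °C; then 6, THF, 0 °C; aq. NH4Cl
Reagents that add atoms: none
Why: Grignard formation followed by Weinreb ketone synthesis; the chelated tetrahedral intermediate should stop the addition at the ketone stage.

Step 5
Reactants: 8 (E)-7-(tert-butyldimethylsilyloxy)-1-[(4-methoxybenzyl)oxy]-6-methylhept-5-en-2-one; 9 (4-carboxybutyl)triphenylphosphonium bromide
Product: 11 (5Z,9E)-11-(tert-butyldimethylsilyloxy)-6-{[(4-methoxybenzyl)oxy]methyl}-10-methylundeca-5,9-dienoic acid, via carboxylate ylide 10 (not isolated)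
Conditions: 9, NaN(SiMe3)2 (2 equiv per 9), THF, 0 °C → rt; then 8, –78 °C → rt; dilute HCl to pH 4
Reagents that add atoms: none
Why: Wittig reaction of a non-stabilised ylide with an α-alkoxy ketone, a substrate class known to place the alkoxymethyl group cis to the ylide-derived chain, which should set the Z C5=C6 geometry and leave the C7 oxygen (PMB ether) and the chain terminus (free acid) differentiated.

Step 6
Reactants: 11 (5Z,9E)-11-(tert-butyldimethylsilyloxy)-6-{[(4-methoxybenzyl)oxy]methyl}-10-methylundeca-5,9-dienoic acid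
Product: 12 2-(trimethylsilyl)ethyl (5Z,9E)-11-(tert-butyldimethylsilyloxy)-6-{[(4-methoxybenzyl)oxy]methyl}-10-methylundeca-5,9-dienoate
Conditions: 2-(trimethylsilyl)ethanol, EDC·HCl, DMAP (cat.), CH2Cl2, 0 °C → rt
Reagents that add atoms: 2-(trimethylsilyl)ethanol, C[Si](C)(C)CCO
Why: Steglich esterification installs a carboxyl protecting group that fluoride removes at the end together with the aryl silyl ethers.

Step 7
Reactants: 12 2-(trimethylsilyl)ethyl (5Z,9E)-11-(tert-butyldimethylsilyloxy)-6-{[(4-methoxybenzyl)oxy]methyl}-10-methylundeca-5,9-dienoate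
Product: 14 2-(trimethylsilyl)ethyl (5Z,9E)-11-(tert-butyldimethylsilyloxy)-2-(diethoxyphosphoryl)-6-{[(4-methoxybenzyl)oxy]methyl}-10-methylundeca-5,9-dienoate (racemic at C2), via phosphonite ester 13 (not isolated)
Conditions: LiN(i-Pr)2, THF, –78 °C; ClP(OEt)2, –78 °C → rt; then H2O2 (30% aq.), 0 °C
Reagents that add atoms: diethyl chlorophosphite, CCOP(Cl)OCC; hydrogen peroxide, OO
Why: C-phosphinylation of an ester lithium enolate with a trivalent phosphorus chloride followed by oxidation to the phosphonate is an established route to α-phosphono esters and avoids the O-phosphorylation seen with chlorophosphates.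

Step 8
Reactants: 15 2',5'-dihydroxyacetophenone
Product: 16 1-[2,5-bis(triisopropylsilyloxy)phenyl]ethanone
Conditions: TIPSCl, imidazole, DMAP (cat.), DMF, 50 °C
Reagents that add atoms: triisopropylsilyl chloride, CC(C)[Si](Cl)(C(C)C)C(C)C
Why: Silylation of both phenols, with warming to overcome the hydrogen-bonded ortho hydroxyl, gives hydrolytically robust aryl silyl ethers that later block the ortho oxygen as a competing nucleophile.

Step 9
Reactants: 16 1-[2,5-bis(triisopropylsilyloxy)phenyl]ethanone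
Product: 17 2-[2,5-bis(triisopropylsilyloxy)phenyl]-2-oxoacetaldehyde
Conditions: SeO2, 1,4-dioxane/H2O (30:1), 90 °C; then azeotropic drying with toluene
Reagents that add atoms: selenium dioxide, O=[Se]=O
Why: Riley oxidation of an aryl methyl ketone to the arylglyoxal is a standard transformation that the bulky aryl silyl ethers should survive.

Step 10
Reactants: 14 2-(trimethylsilyl)ethyl (5Z,9E)-11-(tert-butyldimethylsilyloxy)-2-(diethoxyphosphoryl)-6-{[(4-methoxybenzyl)oxy]methyl}-10-methylundeca-5,9-dienoate; 17 2-[2,5-bis(triisopropylsilyloxy)phenyl]-2-oxoacetaldehyde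
Product: 18 2-(trimethylsilyl)ethyl (E)-4-[2,5-bis(triisopropylsilyloxy)phenyl]-2-[(3Z,7E)-9-(tert-butyldimethylsilyloxy)-4-{[(4-methoxybenzyl)oxy]methyl}-8-methylnona-3,7-dienyl]-4-oxobut-2-enoate
Conditions: NaH, THF, 0 °C; then 17, –78 → 0 °C
Reagents that add atoms: none
Why: Horner–Wadsworth–Emmons olefination of the α-substituted phosphonoacetate with the aldehyde carbon of the glyoxal should form the Ca=C2 bond with the aroyl group trans to the ester (E), as is usual for these reagents.

Step 11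
Reactants: 18 2-(trimethylsilyl)ethyl (E)-4-[2,5-bis(triisopropylsilyloxy)phenyl]-2-[(3Z,7E)-9-(tert-butyldimethylsilyloxy)-4-{[(4-methoxybenzyl)oxy]methyl}-8-methylnona-3,7-dienyl]-4-oxobut-2-enoate
Product: 19 2-(trimethylsilyl)ethyl (E)-4-[2,5-bis(triisopropylsilyloxy)phenyl]-2-[(3Z,7E)-9-(tert-butyldimethylsilyloxy)-4-(hydroxymethyl)-8-methylnona-3,7-dienyl]-4-oxobut-2-enoate
Conditions: DDQ, CH2Cl2/pH 7 phosphate buffer (10:1), 0 °C
Reagents that add atoms: none
Why: Oxidative cleavage of the PMB ether under buffered, near-neutral conditions frees the C7 allylic alcohol without touching silyl ethers, the silylethyl ester or the acceptor, and should not trigger uncatalysed ring closure.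

Step 12
Reactants: 19 2-(trimethylsilyl)ethyl (E)-4-[2,5-bis(triisopropylsilyloxy)phenyl]-2-[(3Z,7E)-9-(tert-butyldimethylsilyloxy)-4-(hydroxymethyl)-8-methylnona-3,7-dienyl]-4-oxobut-2-enoate
Product: 20 2-(trimethylsilyl)ethyl (R)-2-{2-[2,5-bis(triisopropylsilyloxy)phenyl]-2-oxoethyl}-6-[(E)-5-(tert-butyldimethylsilyloxy)-4-methylpent-3-enyl]-2,3,4,7-tetrahydrooxepine-2-carboxylate
Conditions: 9-amino-9-deoxy-epi-quinidine- or 9-amino-9-deoxy-epi-quinine-derived squaramide bearing a 3,5-bis(trifluoromethyl)phenyl group (10 mol%, the pseudo-enantiomer that gives the drawn configuration), toluene (0.01 M), –20 °C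
Reagents that add atoms: none
Why: Proposed new method: the quinuclidine nitrogen acts as a general base on the C7 hydroxyl while the squaramide N–H pair hydrogen-bonds the aryl ketone oxygen, so that oxygen adds to C2 (β to the ketone, α to the ester) and the resulting enol is protonated at Ca, which makes the O1–C2 bond. The closest known reaction types are amine–thiourea and amine–squaramide catalysed intramolecular oxa-Michael additions of hydroxy enones giving five- and six-membered ethers, and hetero-Michael additions to 3-aroylacrylates at the carbon α to the ester; a seven-membered closure onto a fully substituted acceptor carbon has not been shown. The tetrahydrooxepine closes in a 7-exo-trig mode, helped by the Z C5=C6 alkene, which holds the C7 hydroxyl and the C4–C3 tether on the same side. The single stereocentre (R)-C2 is controlled by the catalyst alone, which binds the E-acceptor through the ketone and delivers the tethered oxygen to one face of prochiral C2. Regioselectivity for C2 over Ca follows from the ketone being the stronger acceptor and from seven- rather than eight-membered closure, the silylated ortho-phenol cannot compete as a nucleophile, and high dilution suppresses intermolecular addition. Because the adduct can revert by retro-oxa-Michael reaction and deprotonation at C3 could move the alkene out of conjugation, low temperature, a non-polar solvent and a short contact time are chosen to keep the closure kinetic.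

Step 13
Reactants: 20 2-(trimethylsilyl)ethyl (R)-2-{2-[2,5-bis(triisopropylsilyloxy)phenyl]-2-oxoethyl}-6-[(E)-5-(tert-butyldimethylsilyloxy)-4-methylpent-3-enyl]-2,3,4,7-tetrahydrooxepine-2-carboxylate
Product: 21 2-(trimethylsilyl)ethyl (R)-2-{2-[2,5-bis(triisopropylsilyloxy)phenyl]-2-oxoethyl}-6-[(E)-5-hydroxy-4-methylpent-3-enyl]-2,3,4,7-tetrahydrooxepine-2-carboxylate
Conditions: PPTS (cat.), MeOH/CH2Cl2 (1:1), 0 °C → rt
Reagents that add atoms: none
Why: Acid-catalysed methanolysis cleaves a primary alkyl silyl ether much faster than aryl triisopropylsilyl ethers, and the non-basic medium should not open the β-alkoxy ketone.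

Step 14
Reactants: 22 (E)-4-hydroxycinnamic acid (p-coumaric acid)
Product: 24 (E)-3-[4-(tert-butyldimethylsilyloxy)phenyl]acrylic acid, via silyl ester 23 (not isolated)
Conditions: TBSCl (2.5 equiv), imidazole, DMF, rt; then AcOH/THF/H2O (3:1:1), rt
Reagents that add atoms: tert-butyldimethylsilyl chloride, CC(C)(C)[Si](C)(C)Cl
Why: Bis-silylation followed by selective hydrolysis of the very labile silyl ester under mild aqueous acid, which leaves the aryl silyl ether in place.

Step 15
Reactants: 21 2-(trimethylsilyl)ethyl (R)-2-{2-[2,5-bis(triisopropylsilyloxy)phenyl]-2-oxoethyl}-6-[(E)-5-hydroxy-4-methylpent-3-enyl]-2,3,4,7-tetrahydrooxepine-2-carboxylate; 24 (E)-3-[4-(tert-butyldimethylsilyloxy)phenyl]acrylic acid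
Product: 25 2-(trimethylsilyl)ethyl (R)-2-{2-[2,5-bis(triisopropylsilyloxy)phenyl]-2-oxoethyl}-6-[(E)-5-{(E)-3-[4-(tert-butyldimethylsilyloxy)phenyl]acryloyloxy}-4-methylpent-3-enyl]-2,3,4,7-tetrahydrooxepine-2-carboxylate
Conditions: EDC·HCl, DMAP, CH2Cl2, 0 °C → rt
Reagents that add atoms: none
Why: Steglich esterification of the only free hydroxyl (a primary allylic alcohol) with the cinnamic acid proceeds under weakly basic conditions that should not induce retro-oxa-Michael opening.

Step 16
Reactants: 25 2-(trimethylsilyl)ethyl (R)-2-{2-[2,5-bis(triisopropylsilyloxy)phenyl]-2-oxoethyl}-6-[(E)-5-{(E)-3-[4-(tert-butyldimethylsilyloxy)phenyl]acryloyloxy}-4-methylpent-3-enyl]-2,3,4,7-tetrahydrooxepine-2-carboxylate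
Product: 26 (R)-2-[2-(2,5-dihydroxyphenyl)-2-oxoethyl]-6-{(E)-5-[(E)-3-(4-hydroxyphenyl)acryloyloxy]-4-methylpent-3-enyl}-2,3,4,7-tetrahydrooxepine-2-carboxylic acid (CNP0602535.1)
Conditions: tris(dimethylamino)sulfonium difluorotrimethylsilicate (TASF), DMF, 0 °C → rt; dilute HCl to pH 3 at 0 °C
Reagents that add atoms: none
Why: Fluoride-induced desilylation of the three aryl silyl ethers and β-elimination of the silylethyl ester (ethene and fluorotrimethylsilane) unmask all acidic groups in one operation; the ortho-phenoxide formed first deactivates the ketone toward enolisation, which should protect the ring ether from E1cB opening.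

**Compound list**

1 | 5-bromo-2-methylpent-2-ene | CC(C)=CCCBr | starting material
2 | (E)-5-bromo-2-methylpent-2-en-1-ol | C/C(=C\CCBr)CO | intermediate
3 | [(E)-5-bromo-2-methylpent-2-enyloxy](tert-butyl)dimethylsilane | C/C(=C\CCBr)CO[Si](C)(C)C(C)(C)C | intermediate
4 | 4-methoxybenzyl alcohol | COc1ccc(CO)cc1 | starting material
5 | 2-chloro-N-methoxy-N-methylacetamide | CON(C)C(=O)CCl | starting material
6 | N-methoxy-2-[(4-methoxybenzyl)oxy]-N-methylacetamide | CON(C)C(=O)COCc1ccc(OC)cc1 | intermediate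
7 | [(E)-5-(tert-butyldimethylsilyloxy)-4-methylpent-3-enyl]magnesium bromide | Br[Mg]CC/C=C(\C)CO[Si](C)(C)C(C)(C)C | intermediate
8 | (E)-7-(tert-butyldimethylsilyloxy)-1-[(4-methoxybenzyl)oxy]-6-methylhept-5-en-2-one | COc1ccc(COCC(=O)CC/C=C(\C)CO[Si](C)(C)C(C)(C)C)cc1 | intermediate
9 | (4-carboxybutyl)triphenylphosphonium bromide | [Br-].OC(=O)CCCC[P+](c1ccccc1)(c1ccccc1)c1ccccc1 | starting material
10 | sodium 5-(triphenyl-λ5-phosphanylidene)pentanoate | [Na+].[O-]C(=O)CCCC=P(c1ccccc1)(c1ccccc1)c1ccccc1 | intermediate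
11 | (5Z,9E)-11-(tert-butyldimethylsilyloxy)-6-{[(4-methoxybenzyl)oxy]methyl}-10-methylundeca-5,9-dienoic acid | OC(=O)CCC/C=C(\COCc1ccc(OC)cc1)CC/C=C(\C)CO[Si](C)(C)C(C)(C)C | intermediate
12 | 2-(trimethylsilyl)ethyl (5Z,9E)-11-(tert-butyldimethylsilyloxy)-6-{[(4-methoxybenzyl)oxy]methyl}-10-methylundeca-5,9-dienoate | C[Si](C)(C)CCOC(=O)CCC/C=C(\COCc1ccc(OC)cc1)CC/C=C(\C)CO[Si](C)(C)C(C)(C)C | intermediate
13 | 2-(trimethylsilyl)ethyl (5Z,9E)-11-(tert-butyldimethylsilyloxy)-2-(diethoxyphosphanyl)-6-{[(4-methoxybenzyl)oxy]methyl}-10-methylundeca-5,9-dienoate | C[Si](C)(C)CCOC(=O)C(P(OCC)OCC)CC/C=C(\COCc1ccc(OC)cc1)CC/C=C(\C)CO[Si](C)(C)C(C)(C)C | intermediate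
14 | 2-(trimethylsilyl)ethyl (5Z,9E)-11-(tert-butyldimethylsilyloxy)-2-(diethoxyphosphoryl)-6-{[(4-methoxybenzyl)oxy]methyl}-10-methylundeca-5,9-dienoate (racemic at C2) | C[Si](C)(C)CCOC(=O)C(P(=O)(OCC)OCC)CC/C=C(\COCc1ccc(OC)cc1)CC/C=C(\C)CO[Si](C)(C)C(C)(C)C | intermediate
15 | 2',5'-dihydroxyacetophenone | CC(=O)c1cc(O)ccc1O | starting material
16 | 1-[2,5-bis(triisopropylsilyloxy)phenyl]ethanone | CC(=O)c1cc(O[Si](C(C)C)(C(C)C)C(C)C)ccc1O[Si](C(C)C)(C(C)C)C(C)C | intermediate
17 | 2-[2,5-bis(triisopropylsilyloxy)phenyl]-2-oxoacetaldehyde | O=CC(=O)c1cc(O[Si](C(C)C)(C(C)C)C(C)C)ccc1O[Si](C(C)C)(C(C)C)C(C)C | intermediate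
18 | 2-(trimethylsilyl)ethyl (E)-4-[2,5-bis(triisopropylsilyloxy)phenyl]-2-[(3Z,7E)-9-(tert-butyldimethylsilyloxy)-4-{[(4-methoxybenzyl)oxy]methyl}-8-methylnona-3,7-dienyl]-4-oxobut-2-enoate | COc1ccc(COC/C(CC/C=C(\C)CO[Si](C)(C)C(C)(C)C)=C\CC/C(C(=O)OCC[Si](C)(C)C)=C\C(=O)c2cc(O[Si](C(C)C)(C(C)C)C(C)C)ccc2O[Si](C(C)C)(C(C)C)C(C)C)cc1 | intermediate
19 | 2-(trimethylsilyl)ethyl (E)-4-[2,5-bis(triisopropylsilyloxy)phenyl]-2-[(3Z,7E)-9-(tert-butyldimethylsilyloxy)-4-(hydroxymethyl)-8-methylnona-3,7-dienyl]-4-oxobut-2-enoate | OC/C(CC/C=C(\C)CO[Si](C)(C)C(C)(C)C)=C\CC/C(C(=O)OCC[Si](C)(C)C)=C\C(=O)c1cc(O[Si](C(C)C)(C(C)C)C(C)C)ccc1O[Si](C(C)C)(C(C)C)C(C)C | intermediate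
20 | 2-(trimethylsilyl)ethyl (R)-2-{2-[2,5-bis(triisopropylsilyloxy)phenyl]-2-oxoethyl}-6-[(E)-5-(tert-butyldimethylsilyloxy)-4-methylpent-3-enyl]-2,3,4,7-tetrahydrooxepine-2-carboxylate | C/C(=C\CCC1=CCC[C@@](CC(=O)c2cc(O[Si](C(C)C)(C(C)C)C(C)C)ccc2O[Si](C(C)C)(C(C)C)C(C)C)(C(=O)OCC[Si](C)(C)C)OC1)CO[Si](C)(C)C(C)(C)C | intermediate
21 | 2-(trimethylsilyl)ethyl (R)-2-{2-[2,5-bis(triisopropylsilyloxy)phenyl]-2-oxoethyl}-6-[(E)-5-hydroxy-4-methylpent-3-enyl]-2,3,4,7-tetrahydrooxepine-2-carboxylate | C/C(=C\CCC1=CCC[C@@](CC(=O)c2cc(O[Si](C(C)C)(C(C)C)C(C)C)ccc2O[Si](C(C)C)(C(C)C)C(C)C)(C(=O)OCC[Si](C)(C)C)OC1)CO | intermediate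
22 | (E)-4-hydroxycinnamic acid (p-coumaric acid) | OC(=O)/C=C/c1ccc(O)cc1 | starting material
23 | tert-butyldimethylsilyl (E)-3-[4-(tert-butyldimethylsilyloxy)phenyl]acrylate | CC(C)(C)[Si](C)(C)OC(=O)/C=C/c1ccc(O[Si](C)(C)C(C)(C)C)cc1 | intermediate
24 | (E)-3-[4-(tert-butyldimethylsilyloxy)phenyl]acrylic acid | OC(=O)/C=C/c1ccc(O[Si](C)(C)C(C)(C)C)cc1 | intermediate
25 | 2-(trimethylsilyl)ethyl (R)-2-{2-[2,5-bis(triisopropylsilyloxy)phenyl]-2-oxoethyl}-6-[(E)-5-{(E)-3-[4-(tert-butyldimethylsilyloxy)phenyl]acryloyloxy}-4-methylpent-3-enyl]-2,3,4,7-tetrahydrooxepine-2-carboxylate | C/C(=C\CCC1=CCC[C@@](CC(=O)c2cc(O[Si](C(C)C)(C(C)C)C(C)C)ccc2O[Si](C(C)C)(C(C)C)C(C)C)(C(=O)OCC[Si](C)(C)C)OC1)COC(=O)/C=C/c1ccc(O[Si](C)(C)C(C)(C)C)cc1 | intermediate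
26 | (R)-2-[2-(2,5-dihydroxyphenyl)-2-oxoethyl]-6-{(E)-5-[(E)-3-(4-hydroxyphenyl)acryloyloxy]-4-methylpent-3-enyl}-2,3,4,7-tetrahydrooxepine-2-carboxylic acid | C/C(=C\CCC1=CCC[C@@](CC(=O)c2cc(O)ccc2O)(C(=O)O)OC1)COC(=O)/C=C/c1ccc(O)cc1 | target

**Step count**

Total step count: 16.
Longest linear sequence: 12 steps (steps 1, 2, 4, 5, 6, 7, 10, 11, 12, 13, 15, 16).

**Steps most likely to fail**

1. Step 12 (oxa-Michael ring closure). The seven-membered closure onto a fully substituted carbon may be slow or reversible, facial selectivity may be poor, or the amine may shift the acceptor alkene out of conjugation by deprotonation at C3. Fallback: setting out from 19, closure with a catalytic achiral Brønsted base (DBU, THF, 0 °C), the usual way of running intramolecular oxa-Michael additions of hydroxy enones, should give the racemic tetrahydrooxepine ester F1. The enantiomers are then separated by preparative HPLC on a polysaccharide-based chiral stationary phase, and the (R)-enantiomer is compound 20, where the route is rejoined.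

2. Step 5 (Wittig reaction). The Z/E selectivity may erode with the carboxylate-bearing ylide, or the basic ylide may enolise the α-alkoxy ketone instead of adding. Fallback: setting out from bromide 3, alkylation of commercial methyl bis(2,2,2-trifluoroethyl)phosphonoacetate (NaH, NaI, DMSO) should give the α-alkylated phosphonate F2. Still–Gennari olefination with pent-4-enal (KN(SiMe3)2, 18-crown-6, THF, –78 °C) then gives the Z-configured dienoate F3, and i-Bu2AlH reduction the allylic alcohol F4. Etherification (NaH, 4-methoxybenzyl chloride, Bu4NI, THF) gives the PMB ether F5. Hydroboration of the terminal vinyl group with 9-borabicyclo[3.3.1]nonane and NaOH/H2O2 work-up gives the primary alcohol F6. Oxidation with TEMPO/PhI(OAc)2 in aqueous MeCN leads to acid 11, where the route is rejoined.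

3. Step 10 (Horner–Wadsworth–Emmons olefination). The phosphonate carbanion may add in conjugate fashion to the highly electrophilic product, the glyoxal may react as its hydrate, or the E/Z selectivity may be low. Fallback: setting out from ester 12 and glyoxal 17 (steps 7 and 10 are bypassed), the lithium enolate of 12 (LiN(i-Pr)2, THF, –78 °C) adds to the aldehyde carbon of 17 to give the aldol adduct F7. Mesylation (MsCl, Et3N, CH2Cl2, 0 °C) gives the mesylate F8, and DBU-mediated E1cB elimination through the ester enolate should give the thermodynamically preferred E-acrylate, compound 18, where the route is rejoined.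

**Further compounds**

F1 | step 12 | racemic 2-(trimethylsilyl)ethyl 2-{2-[2,5-bis(triisopropylsilyloxy)phenyl]-2-oxoethyl}-6-[(E)-5-(tert-butyldimethylsilyloxy)-4-methylpent-3-enyl]-2,3,4,7-tetrahydrooxepine-2-carboxylate | C/C(=C\CCC1=CCCC(CC(=O)c2cc(O[Si](C(C)C)(C(C)C)C(C)C)ccc2O[Si](C(C)C)(C(C)C)C(C)C)(C(=O)OCC[Si](C)(C)C)OC1)CO[Si](C)(C)C(C)(C)C
F2 | step 5 | methyl (E)-2-[bis(2,2,2-trifluoroethoxy)phosphoryl]-7-(tert-butyldimethylsilyloxy)-6-methylhept-5-enoate | COC(=O)C(CC/C=C(\C)CO[Si](C)(C)C(C)(C)C)P(=O)(OCC(F)(F)F)OCC(F)(F)F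
F3 | step 5 | methyl (2Z)-2-[(E)-5-(tert-butyldimethylsilyloxy)-4-methylpent-3-enyl]hepta-2,6-dienoate | COC(=O)/C(CC/C=C(\C)CO[Si](C)(C)C(C)(C)C)=C\CCC=C
F4 | step 5 | (2Z)-2-[(E)-5-(tert-butyldimethylsilyloxy)-4-methylpent-3-enyl]hepta-2,6-dien-1-ol | OC/C(CC/C=C(\C)CO[Si](C)(C)C(C)(C)C)=C\CCC=C
F5 | step 5 | tert-butyl{[(2E,6Z)-6-{[(4-methoxybenzyl)oxy]methyl}-2-methylundeca-2,6,10-trienyl]oxy}dimethylsilane | COc1ccc(COC/C(CC/C=C(\C)CO[Si](C)(C)C(C)(C)C)=C\CCC=C)cc1
F6 | step 5 | (5Z,9E)-11-(tert-butyldimethylsilyloxy)-6-{[(4-methoxybenzyl)oxy]methyl}-10-methylundeca-5,9-dien-1-ol | COc1ccc(COC/C(CC/C=C(\C)CO[Si](C)(C)C(C)(C)C)=C\CCCCO)cc1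
F7 | step 10 | 2-(trimethylsilyl)ethyl (5Z,9E)-2-{2-[2,5-bis(triisopropylsilyloxy)phenyl]-1-hydroxy-2-oxoethyl}-11-(tert-butyldimethylsilyloxy)-6-{[(4-methoxybenzyl)oxy]methyl}-10-methylundeca-5,9-dienoate (diastereomer mixture) | C[Si](C)(C)CCOC(=O)C(C(O)C(=O)c1cc(O[Si](C(C)C)(C(C)C)C(C)C)ccc1O[Si](C(C)C)(C(C)C)C(C)C)CC/C=C(\COCc1ccc(OC)cc1)CC/C=C(\C)CO[Si](C)(C)C(C)(C)C
F8 | step 10 | 2-(trimethylsilyl)ethyl (5Z,9E)-2-{2-[2,5-bis(triisopropylsilyloxy)phenyl]-1-(methylsulfonyloxy)-2-oxoethyl}-11-(tert-butyldimethylsilyloxy)-6-{[(4-methoxybenzyl)oxy]methyl}-10-methylundeca-5,9-dienoate (diastereomer mixture) | C[Si](C)(C)CCOC(=O)C(C(OS(C)(=O)=O)C(=O)c1cc(O[Si](C(C)C)(C(C)C)C(C)C)ccc1O[Si](C(C)C)(C(C)C)C(C)C)CC/C=C(\COCc1ccc(OC)cc1)CC/C=C(\C)CO[Si](C)(C)C(C)(C)C
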